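Read the share asked for as a survival: of all that became target, how much still stood as target. Starting material that never became target stays out of it, so the share needs a clock for target.

| flask | starting material | gas phase | remark | time |
|---|---|---|---|---|
| spring | 0.57 mM | 0.079 mM (held) | run made earlier |  |
| noon | 1.1 mM | 0.079 mM (held) | run made earlier |  |
| summer | 2.4 mM | 0.079 mM (held) | run made earlier |  |
| Wednesday's | 2.0 mM | 0.079 mM (held) |  | 15 min |
| Saturday's | 0.50 mM | 0.079 mM (held) |  | 4.0 min |

| run | time / min | target / % | over-reacted product / % |
|---|---|---|---|
| spring | 1.00 | 52.9 | 1.8 |
| spring | 2.50 | 25.8 | 5.4 |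
| spring | 5.00 | 6.7 | 7.1 |
| spring | 8.00 | 0.3 | 8.2 |
| spring | 10.0 | 0.3 | 9.1 |
| noon | 0.833 | 49.3 | 1.7 |
| noon | 1.50 | 41.3 | 3.7 |
| noon | 3.00 | 17.1 | 6.1 |
| noon | 6.00 | 2.9 | 7.3 |
| noon | 10.0 | 0.6 | 7.6 |
| summer | 0.833 | 39.7 | 2.0 |
| summer | 1.50 | 31.5 | 2.3 |
| summer | 3.00 | 13.6 | 3.1 |
| summer | 6.00 | 1.5 | 5.6 |
| summer | 10.0 | 0.4 | 6.6 |

(readings scatter by 0.5 percentage points)

1. the flask that ends with the higher share of target in all that became target or over-reacted product or over-reaction product, or "neither" when 2 percentage points or less lies between them (Wednesday's / Saturday's / neither)
2. share of target in all that became target or over-reacted product or over-reaction product, Wednesday's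
3. share of target in all that became target or over-reacted product or over-reaction product, Saturday's

- the analysis behind the earlier runs scatters by 0.5 percentage points, standard deviation
- at the start none of the gas phase is in solution

The noon run gave that clock. Target fell from 17.1% at 3.00 min to 2.9% at 6.00 min, a pseudo-first-order fall with a half-life of 1.17 min. I carried this reading as the tail half-life, the time in which target halves once its making is over.

I then solved two extreme flasks. If all target was born at the start, the share was 9.39% for Saturday's and 0.0140% for Wednesday's. If all of it was born at 1.00 min, they became 17.0% and 0.0253%. I took the real flasks to lie between these as an estimate, not a bound: no target is older than its flask, and the spring run already held 52.9% at 1.00 min, though some target might still be born after that time. Even late Wednesday's stood far below early Saturday's, so I committed to Saturday's.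

The forecast also chose Saturday's, with 0.2% for Wednesday's and 12% for Saturday's, holding that “essentially all starting material should have converted”. Its Saturday's figure lay inside my range, and its Wednesday's figure lay above mine.

The flasks gave Saturday's: 0.0146% for Wednesday's and 12.1% for Saturday's.

    gas phase ⇌ dissolved gas, rate k1*(csat - [dissolved gas]) (kL = 8.50 s⁻¹)
    starting material + dissolved gas → target (k = 450 M⁻¹ s⁻¹)
    dissolved gas + target → over-reacted product (k = 12.0 M⁻¹ s⁻¹)
    2 starting material → self-condensation product (k = 8.50 M⁻¹ s⁻¹)
    dissolved gas ⇌ dormant form (K = 300, k = 0.0160 s⁻¹)
    target → over-reaction product (k = 0.00920 s⁻¹)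

In Saturday's, half of the making of target was done by 0.309 min, sooner than the 1.3 min half-life of target by its passing into over-reaction product at 4.00 min. That half-life is shorter than Saturday's 4.0 min. By my tail half-life, Saturday's 12.1% means an age of 3.57 min, as if all target was born at 0.430 min. For the same flask left until 2.5 min, the tail half-life carries that share back to 29.4%, and the flask stood at 29.7%.

The numbers in the tables were computed with constants of no real substance.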